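**Plan**

- Retrosynthesis: after removal of fifteen benzyl groups and two carboxyl groups, ring A is cut at the two C–C bonds that join the hydroxyl carbons flanking its ether carbon to the two CH carbons. The O–C bond between the ring B oxygen and that ether carbon is cut next, then the four diaryl ether C–O bonds B–C, C–D, D–E and E–F, each on the side of the ring that carried bromine.
- Enabling feature: in ring A the ether carbon lies between two C–OH carbons, which is the O–C(C=O)2 array of an aryloxymalonate; the remaining CH–C(OH)–CH triad is the C2–C3–C4 unit of a 1,3-acetonedicarboxylate.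
- Forward: the ring F phenol is extended ring by ring (E, D, C, B) by alternating Ullmann etherification with a bromobenzaldehyde (formyl ortho or para to bromine) and Baeyer–Villiger excision of the formyl carbon, which unmasks the next phenol.
- The ring B phenol is O-alkylated with a chloromalonate, ring A is closed last by the [3+3] Claisen–Dieckmann annulation, and a single hydrogenolysis removes all benzyl groups with loss of both carboxyl groups.
- Stereochemistry: the target has no stereocentre, so nothing has to be set or preserved.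

Key step: step 16

Remark on the chemistry: rings are lettered A to F along the chain from the terminal phloroglucinol (A) to the terminal 3,4,5-trihydroxyphenoxy ring (F). Benzyl esters are used on both annulation partners so that the alkoxide released in the key step matches the ester alkoxide, and so that the final hydrogenolysis frees the diacid without any basic saponification.

**Route**

Step 1
Reactants: 1 3,4,5-trihydroxybenzaldehyde
Product: 2 3,4,5-tris(benzyloxy)benzaldehyde
Conditions: BnBr (3.5 equiv), K2CO3, DMF, 60 °C, N2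
Reagents that add atoms: benzyl bromide, BrCc1ccccc1
Why: Williamson etherification, in which K2CO3 deprotonates all three phenols and each phenoxide displaces bromide from benzyl bromide while the aldehyde is untouched.

Step 2
Reactants: 2 3,4,5-tris(benzyloxy)benzaldehyde
Product: 4 3,4,5-tris(benzyloxy)phenol, via aryl formate 3 (not isolated)
Conditions: mCPBA, CH2Cl2, 0 °C to rt; then K2CO3 (0.2 equiv), MeOH, rt
Reagents that add atoms: 3-chloroperoxybenzoic acid, O=C(OO)c1cccc(Cl)c1
Why: Baeyer–Villiger oxidation of an electron-rich benzaldehyde, in which the trialkoxyaryl group migrates in preference to hydride to give formate 3, which base-catalysed methanolysis cleaves to the phenol.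

Step 3
Reactants: 2 3,4,5-tris(benzyloxy)benzaldehyde
Product: 5 2-bromo-3,4,5-tris(benzyloxy)benzaldehyde
Conditions: NBS (1.1 equiv), MeCN, rt, dark
Reagents that add atoms: N-bromosuccinimide, O=C1CCC(=O)N1Br
Why: Electrophilic aromatic bromination at one of the two equivalent free ring positions, each ortho and para to a benzyloxy group; the formyl group and the first bromine deactivate the ring towards a second substitution.

Step 4
Reactants: 6 4-bromo-3,5-dimethoxybenzaldehyde
Product: 7 4-bromo-3,5-dihydroxybenzaldehyde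
Conditions: BBr3 (3 equiv), CH2Cl2, −78 °C to rt; H2O
Reagents that add atoms: none
Why: Lewis-acid demethylation of aryl methyl ethers by BBr3, which leaves the aryl bromide intact and returns the aldehyde on aqueous work-up.

Step 5
Reactants: 7 4-bromo-3,5-dihydroxybenzaldehyde
Product: 8 3,5-bis(benzyloxy)-4-bromobenzaldehyde
Conditions: BnBr (2.3 equiv), K2CO3, DMF, 60 °C
Reagents that add atoms: benzyl bromide, BrCc1ccccc1
Why: Williamson etherification of the two phenols flanking the bromine, which is inert to phenoxide under these conditions.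

Step 6
Reactants: 4 3,4,5-tris(benzyloxy)phenol; 5 2-bromo-3,4,5-tris(benzyloxy)benzaldehyde
Product: 9 EF aldehyde 3,4,5-tris(benzyloxy)-2-[3,4,5-tris(benzyloxy)phenoxy]benzaldehyde
Conditions: CuI (20 mol%), N,N-dimethylglycine (40 mol%), Cs2CO3, 1,4-dioxane, 100 °C, Ar
Reagents that add atoms: none
Why: Ullmann diaryl ether synthesis, in which the ortho-formyl group assists insertion of monovalent copper into the C–Br bond of 5 and the phenoxide of 4 has two free ortho positions.

Step 7
Reactants: 9 EF aldehyde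
Product: 11 EF phenol 3,4,5-tris(benzyloxy)-2-[3,4,5-tris(benzyloxy)phenoxy]phenol, via EF formate 10 (not isolated)
Conditions: mCPBA, CH2Cl2, 0 °C to rt; then K2CO3 (0.2 equiv), MeOH, rt
Reagents that add atoms: 3-chloroperoxybenzoic acid, O=C(OO)c1cccc(Cl)c1
Why: Baeyer–Villiger oxidation in which the aryl group, carrying an ortho aryloxy and a para benzyloxy donor, migrates to oxygen, followed by methanolysis of the formate.

Step 8
Reactants: 11 EF phenol; 8 3,5-bis(benzyloxy)-4-bromobenzaldehyde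
Product: 12 DEF aldehyde 3,5-bis(benzyloxy)-4-(EF-aryloxy)benzaldehyde
Conditions: CuI (20 mol%), N,N-dimethylglycine (40 mol%), Cs2CO3, 1,4-dioxane, 100 °C, Ar
Reagents that add atoms: none
Why: Ullmann diaryl ether synthesis, in which the para-formyl group lowers the electron density at the bromine-bearing carbon of 8 and offsets its two flanking benzyloxy groups, while the phenoxide of 11 has only one ortho substituent.

Step 9
Reactants: 12 DEF aldehyde
Product: 14 DEF phenol 3,5-bis(benzyloxy)-4-(EF-aryloxy)phenol, via DEF formate 13 (not isolated)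
Conditions: mCPBA, CH2Cl2, 0 °C to rt; then K2CO3 (0.2 equiv), MeOH, rt
Reagents that add atoms: 3-chloroperoxybenzoic acid, O=C(OO)c1cccc(Cl)c1
Why: Baeyer–Villiger oxidation of a 3,4,5-trioxygenated benzaldehyde, whose para aryloxy group drives aryl migration, followed by methanolysis of the formate.

Step 10
Reactants: 14 DEF phenol; 5 2-bromo-3,4,5-tris(benzyloxy)benzaldehyde
Product: 15 CDEF aldehyde 3,4,5-tris(benzyloxy)-2-(DEF-aryloxy)benzaldehyde
Conditions: CuI (20 mol%), N,N-dimethylglycine (40 mol%), Cs2CO3, 1,4-dioxane, 100 °C, Ar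
Reagents that add atoms: none
Why: Ullmann diaryl ether synthesis of the same kind as step 6: ortho-formyl-activated bromide and a phenoxide with two free ortho positions.

Step 11
Reactants: 15 CDEF aldehyde
Product: 17 CDEF phenol 3,4,5-tris(benzyloxy)-2-(DEF-aryloxy)phenol, via CDEF formate 16 (not isolated)
Conditions: mCPBA, CH2Cl2, 0 °C to rt; then K2CO3 (0.2 equiv), MeOH, rt
Reagents that add atoms: 3-chloroperoxybenzoic acid, O=C(OO)c1cccc(Cl)c1
Why: Baeyer–Villiger oxidation of the same kind as step 7, with migration of the aryl group bearing ortho aryloxy and para benzyloxy donors, followed by methanolysis of the formate.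

Step 12
Reactants: 17 CDEF phenol; 8 3,5-bis(benzyloxy)-4-bromobenzaldehyde
Product: 18 BCDEF aldehyde 3,5-bis(benzyloxy)-4-(CDEF-aryloxy)benzaldehyde
Conditions: CuI (20 mol%), N,N-dimethylglycine (40 mol%), Cs2CO3, 1,4-dioxane, 100 °C, Ar
Reagents that add atoms: none
Why: Ullmann diaryl ether synthesis of the same kind as step 8: para-formyl-activated bromide and a phenoxide with a single ortho substituent.

Step 13
Reactants: 18 BCDEF aldehyde
Product: 20 BCDEF phenol 3,5-bis(benzyloxy)-4-(CDEF-aryloxy)phenol, via BCDEF formate 19 (not isolated)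
Conditions: mCPBA, CH2Cl2, 0 °C to rt; then K2CO3 (0.2 equiv), MeOH, rt
Reagents that add atoms: 3-chloroperoxybenzoic acid, O=C(OO)c1cccc(Cl)c1
Why: Baeyer–Villiger oxidation of the same kind as step 9, followed by methanolysis, which frees the ring B hydroxyl that will carry ring A.

Step 14
Reactants: 21 dibenzyl malonate
Product: 22 dibenzyl 2-chloromalonate
Conditions: SO2Cl2 (1.0 equiv), CH2Cl2, 0 °C to 40 °C
Reagents that add atoms: sulfuryl chloride, O=S(=O)(Cl)Cl
Why: α-Chlorination of a malonate through its enol with SO2Cl2, held at the monochloride by using one equivalent.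

Step 15
Reactants: 20 BCDEF phenol; 22 dibenzyl 2-chloromalonate
Product: 23 dibenzyl 2-(BCDEF-aryloxy)malonate
Conditions: 22 (1.3 equiv), K2CO3, acetone, 50 °C
Reagents that add atoms: none
Why: SN2 O-alkylation of a phenoxide by an α-chloromalonate (Williamson-type), the standard entry to aryloxymalonates; the ring B phenoxide has two free ortho positions.

Step 16
Reactants: 23 dibenzyl 2-(BCDEF-aryloxy)malonate; 24 dibenzyl 1,3-acetonedicarboxylate
Product: 26 dibenzyl 5-(BCDEF-aryloxy)-2,4,6-trihydroxyisophthalate, via open-chain Claisen adduct 25 (not isolated)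
Conditions: 24 (2 equiv), NaH (3 equiv), toluene, 0 °C to 100 °C; then 1 M HCl
Reagents that add atoms: none
Why: Proposed new method: the sodium enolate of 24 is C-acylated by one ester of 23 (crossed Claisen condensation, giving 25), the second methylene of the acetonedicarboxylate unit then attacks the remaining malonate ester in a Dieckmann-type 6-exo-trig (enolendo) closure that forms ring A, and the resulting cyclohexane-1,3,5-trione enolises to the aromatic triolate. The closest known reaction is the alkoxide-mediated condensation of dialkyl malonates with dialkyl 1,3-acetonedicarboxylates to 2,4,6-trihydroxyisophthalates; what is new is the aryloxy substituent on the malonate carbon, whose inductive effect should raise the electrophilicity of both ester carbonyls and whose one remaining hydrogen is what the final enolisation needs. No stereocentre is created, since the two sp3 centres of 25 end as aromatic carbons. The step needs C- rather than O-acylation in the ring closure and cross- rather than self-condensation: every acyl transfer is reversible under the benzyloxide that the reaction itself releases, so an enol lactone (pyranone) or a wrongly acylated adduct reopens, while the triolate of 26 is the only irreversible outlet that contains the malonate. Compound 23 has a single acidic carbon and cannot build a ring on its own, and the self-condensation of 24 is tolerated by using it in excess.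

Step 17
Reactants: 26 dibenzyl 5-(BCDEF-aryloxy)-2,4,6-trihydroxyisophthalate
Product: 28 CNP0114537.0, via hexamer diacid 27 (not isolated)
Conditions: H2 (1 atm), Pd(OH)2/C, THF–MeOH, rt; filter under Ar; then degassed H2O–THF, 60 °C
Reagents that add atoms: none
Why: Palladium-catalysed hydrogenolysis cleaves the thirteen benzyl ethers and both benzyl esters to toluene, and the 2,4,6-trihydroxyisophthalic acid 27, a β-keto acid through its keto tautomer, loses two molecules of CO2 on gentle warming.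

**Compound list**

1 | 3,4,5-trihydroxybenzaldehyde | O=Cc1cc(O)c(O)c(O)c1 | starting material
2 | 3,4,5-tris(benzyloxy)benzaldehyde | O=Cc1cc(OCc9ccccc9)c(OCc9ccccc9)c(OCc9ccccc9)c1 | intermediate
3 | 3,4,5-tris(benzyloxy)phenyl formate | O=COc1cc(OCc9ccccc9)c(OCc9ccccc9)c(OCc9ccccc9)c1 | intermediate
4 | 3,4,5-tris(benzyloxy)phenol (ring F) | Oc1cc(OCc9ccccc9)c(OCc9ccccc9)c(OCc9ccccc9)c1 | intermediate
5 | 2-bromo-3,4,5-tris(benzyloxy)benzaldehyde (rings E and C) | O=Cc1cc(OCc9ccccc9)c(OCc9ccccc9)c(OCc9ccccc9)c1Br | intermediate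
6 | 4-bromo-3,5-dimethoxybenzaldehyde | COc1cc(C=O)cc(OC)c1Br | starting material
7 | 4-bromo-3,5-dihydroxybenzaldehyde | O=Cc1cc(O)c(Br)c(O)c1 | intermediate
8 | 3,5-bis(benzyloxy)-4-bromobenzaldehyde (rings D and B) | O=Cc1cc(OCc9ccccc9)c(Br)c(OCc9ccccc9)c1 | intermediate
9 | EF aldehyde: 3,4,5-tris(benzyloxy)-2-[3,4,5-tris(benzyloxy)phenoxy]benzaldehyde | O=Cc1cc(OCc9ccccc9)c(OCc9ccccc9)c(OCc9ccccc9)c1Oc1cc(OCc9ccccc9)c(OCc9ccccc9)c(OCc9ccccc9)c1 | intermediate
10 | EF formate: formate ester of 11 | O=COc1cc(OCc9ccccc9)c(OCc9ccccc9)c(OCc9ccccc9)c1Oc1cc(OCc9ccccc9)c(OCc9ccccc9)c(OCc9ccccc9)c1 | intermediate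
11 | EF phenol: 3,4,5-tris(benzyloxy)-2-[3,4,5-tris(benzyloxy)phenoxy]phenol | Oc1cc(OCc9ccccc9)c(OCc9ccccc9)c(OCc9ccccc9)c1Oc1cc(OCc9ccccc9)c(OCc9ccccc9)c(OCc9ccccc9)c1 | intermediate
12 | DEF aldehyde: 3,5-bis(benzyloxy)-4-aryloxybenzaldehyde, the aryloxy group being 11 less its hydroxyl hydrogen | O=Cc1cc(OCc9ccccc9)c(Oc2cc(OCc9ccccc9)c(OCc9ccccc9)c(OCc9ccccc9)c2Oc2cc(OCc9ccccc9)c(OCc9ccccc9)c(OCc9ccccc9)c2)c(OCc9ccccc9)c1 | intermediate
13 | DEF formate: formate ester of 14 | O=COc1cc(OCc9ccccc9)c(Oc2cc(OCc9ccccc9)c(OCc9ccccc9)c(OCc9ccccc9)c2Oc2cc(OCc9ccccc9)c(OCc9ccccc9)c(OCc9ccccc9)c2)c(OCc9ccccc9)c1 | intermediate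
14 | DEF phenol: 3,5-bis(benzyloxy)-4-aryloxyphenol, aryloxy as in 12 | Oc1cc(OCc9ccccc9)c(Oc2cc(OCc9ccccc9)c(OCc9ccccc9)c(OCc9ccccc9)c2Oc2cc(OCc9ccccc9)c(OCc9ccccc9)c(OCc9ccccc9)c2)c(OCc9ccccc9)c1 | intermediate
15 | CDEF aldehyde: 3,4,5-tris(benzyloxy)-2-aryloxybenzaldehyde, the aryloxy group being 14 less its hydroxyl hydrogen | O=Cc1cc(OCc9ccccc9)c(OCc9ccccc9)c(OCc9ccccc9)c1Oc1cc(OCc9ccccc9)c(Oc2cc(OCc9ccccc9)c(OCc9ccccc9)c(OCc9ccccc9)c2Oc2cc(OCc9ccccc9)c(OCc9ccccc9)c(OCc9ccccc9)c2)c(OCc9ccccc9)c1 | intermediate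
16 | CDEF formate: formate ester of 17 | O=COc1cc(OCc9ccccc9)c(OCc9ccccc9)c(OCc9ccccc9)c1Oc1cc(OCc9ccccc9)c(Oc2cc(OCc9ccccc9)c(OCc9ccccc9)c(OCc9ccccc9)c2Oc2cc(OCc9ccccc9)c(OCc9ccccc9)c(OCc9ccccc9)c2)c(OCc9ccccc9)c1 | intermediate
17 | CDEF phenol: 3,4,5-tris(benzyloxy)-2-aryloxyphenol, aryloxy as in 15 | Oc1cc(OCc9ccccc9)c(OCc9ccccc9)c(OCc9ccccc9)c1Oc1cc(OCc9ccccc9)c(Oc2cc(OCc9ccccc9)c(OCc9ccccc9)c(OCc9ccccc9)c2Oc2cc(OCc9ccccc9)c(OCc9ccccc9)c(OCc9ccccc9)c2)c(OCc9ccccc9)c1 | intermediate
18 | BCDEF aldehyde: 3,5-bis(benzyloxy)-4-aryloxybenzaldehyde, the aryloxy group being 17 less its hydroxyl hydrogen | O=Cc1cc(OCc9ccccc9)c(Oc2cc(OCc9ccccc9)c(OCc9ccccc9)c(OCc9ccccc9)c2Oc2cc(OCc9ccccc9)c(Oc3cc(OCc9ccccc9)c(OCc9ccccc9)c(OCc9ccccc9)c3Oc3cc(OCc9ccccc9)c(OCc9ccccc9)c(OCc9ccccc9)c3)c(OCc9ccccc9)c2)c(OCc9ccccc9)c1 | intermediate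
19 | BCDEF formate: formate ester of 20 | O=COc1cc(OCc9ccccc9)c(Oc2cc(OCc9ccccc9)c(OCc9ccccc9)c(OCc9ccccc9)c2Oc2cc(OCc9ccccc9)c(Oc3cc(OCc9ccccc9)c(OCc9ccccc9)c(OCc9ccccc9)c3Oc3cc(OCc9ccccc9)c(OCc9ccccc9)c(OCc9ccccc9)c3)c(OCc9ccccc9)c2)c(OCc9ccccc9)c1 | intermediate
20 | BCDEF phenol: 3,5-bis(benzyloxy)-4-aryloxyphenol, aryloxy as in 18 (thirteen benzyl ethers, one free hydroxyl on ring B) | Oc1cc(OCc9ccccc9)c(Oc2cc(OCc9ccccc9)c(OCc9ccccc9)c(OCc9ccccc9)c2Oc2cc(OCc9ccccc9)c(Oc3cc(OCc9ccccc9)c(OCc9ccccc9)c(OCc9ccccc9)c3Oc3cc(OCc9ccccc9)c(OCc9ccccc9)c(OCc9ccccc9)c3)c(OCc9ccccc9)c2)c(OCc9ccccc9)c1 | intermediate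
21 | dibenzyl malonate | O=C(CC(=O)OCc1ccccc1)OCc1ccccc1 | starting material
22 | dibenzyl 2-chloromalonate | O=C(OCc1ccccc1)C(Cl)C(=O)OCc1ccccc1 | intermediate
23 | dibenzyl 2-(BCDEF-aryloxy)malonate: C2 of dibenzyl malonate bonded to the oxygen of 20 | O=C(OCc9ccccc9)C(C(=O)OCc9ccccc9)Oc1cc(OCc9ccccc9)c(Oc2cc(OCc9ccccc9)c(OCc9ccccc9)c(OCc9ccccc9)c2Oc2cc(OCc9ccccc9)c(Oc3cc(OCc9ccccc9)c(OCc9ccccc9)c(OCc9ccccc9)c3Oc3cc(OCc9ccccc9)c(OCc9ccccc9)c(OCc9ccccc9)c3)c(OCc9ccccc9)c2)c(OCc9ccccc9)c1 | intermediate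
24 | dibenzyl 1,3-acetonedicarboxylate (dibenzyl 3-oxopentanedioate) | O=C(CC(=O)OCc1ccccc1)CC(=O)OCc1ccccc1 | starting material
25 | open-chain Claisen adduct: dibenzyl 2-(BCDEF-aryloxy)-4-(benzyloxycarbonyl)-3,5-dioxoheptanedioate (mixture of stereoisomers and enol forms) | O=C(OCc9ccccc9)CC(=O)C(C(=O)OCc9ccccc9)C(=O)C(C(=O)OCc9ccccc9)Oc1cc(OCc9ccccc9)c(Oc2cc(OCc9ccccc9)c(OCc9ccccc9)c(OCc9ccccc9)c2Oc2cc(OCc9ccccc9)c(Oc3cc(OCc9ccccc9)c(OCc9ccccc9)c(OCc9ccccc9)c3Oc3cc(OCc9ccccc9)c(OCc9ccccc9)c(OCc9ccccc9)c3)c(OCc9ccccc9)c2)c(OCc9ccccc9)c1 | intermediate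
26 | dibenzyl 5-(BCDEF-aryloxy)-2,4,6-trihydroxyisophthalate (ring A closed; aryloxy is 20 less its hydroxyl hydrogen) | O=C(OCc9ccccc9)c1c(O)c(C(=O)OCc9ccccc9)c(O)c(Oc2cc(OCc9ccccc9)c(Oc3cc(OCc9ccccc9)c(OCc9ccccc9)c(OCc9ccccc9)c3Oc3cc(OCc9ccccc9)c(Oc4cc(OCc9ccccc9)c(OCc9ccccc9)c(OCc9ccccc9)c4Oc4cc(OCc9ccccc9)c(OCc9ccccc9)c(OCc9ccccc9)c4)c(OCc9ccccc9)c3)c(OCc9ccccc9)c2)c1O | intermediate
27 | hexamer diacid: 28 with a carboxyl group on each of the two CH carbons of ring A | OC(=O)c1c(O)c(C(=O)O)c(O)c(Oc2cc(O)c(Oc3cc(O)c(O)c(O)c3Oc3cc(O)c(Oc4cc(O)c(O)c(O)c4Oc4cc(O)c(O)c(O)c4)c(O)c3)c(O)c2)c1O | intermediate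
28 | CNP0114537.0 (hexameric phlorotannin, sixteen free hydroxyls) | Oc1cc(O)c(Oc2cc(O)c(Oc3cc(O)c(O)c(O)c3Oc3cc(O)c(Oc4cc(O)c(O)c(O)c4Oc4cc(O)c(O)c(O)c4)c(O)c3)c(O)c2)c(O)c1 | target

**Totals**

Total step count: 17.
Longest linear sequence: 13 steps (1 → 2 → 4 → 9 → 11 → 12 → 14 → 15 → 17 → 18 → 20 → 23 → 26 → 28; steps 1, 2, 6 to 13, 15, 16, 17).

**Steps most likely to fail**

1. Step 16 (Proposed new method). Under the basic conditions 23 is largely held as its own enolate, a poor acylating agent, so the crossed Claisen step may be slower than the self-condensation of 24 or than thermal loss of benzyl ester groups, and ring A would not form. Fallback with known chemistry: ring A is attached instead of built, by one more round of the coupling and oxidation already used for ring B. The fallback sets out from phenol 20. CuI-catalysed Ullmann coupling with bromo aldehyde 8 should give the hexamer aldehyde F1. Baeyer–Villiger oxidation with mCPBA would lead to the hexamer formate F2, and methanolysis to the hexamer phenol F3, in which ring A carries two benzyl ethers and one free hydroxyl. Hydrogenolysis of its fifteen benzyl ethers over Pd(OH)2/C rejoins the route at 28.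

2. Step 12. Insertion of copper into the C–Br bond of 8, which is flanked by two benzyloxy groups, may become slower than hydrodebromination and catalyst decay once the phenoxide partner is the bulky tetramer, leaving 17 unconsumed. Fallback: a metal-free SNAr in place of the copper coupling, since addition to a C–F carbon is much less sensitive to the flanking groups. Commercial 4-fluoro-3,5-dimethoxybenzaldehyde F4 would be demethylated with BBr3 to 4-fluoro-3,5-dihydroxybenzaldehyde F5 and benzylated (BnBr, K2CO3) to 3,5-bis(benzyloxy)-4-fluorobenzaldehyde F6. The fallback sets out from 17, whose caesium phenoxide (Cs2CO3, DMSO, 110 °C) displaces the fluoride para to the formyl group, and it returns to the route at 18. The same switch would serve step 8 (11 to 12).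

3. Step 15. Proton transfer from the acidic chloromalonate to the phenoxide, followed by self-condensation of the chloromalonate anion, or halogen transfer to the electron-rich ring B, may outpace O-alkylation of the precious pentamer. Fallback: carbenoid O–H insertion in place of SN2 alkylation. Dibenzyl 2-diazomalonate F7 would be made from 21 by diazo transfer (4-acetamidobenzenesulfonyl azide, Et3N, MeCN). The fallback sets out from 20: F7 is added slowly to 20 and Rh2(OAc)4 (1 mol%) in toluene at 80 °C, and insertion of the rhodium carbenoid into the phenolic O–H bond returns to the route at 23.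

**Further compounds**

F1 | step 16 | hexamer aldehyde: 3,5-bis(benzyloxy)-4-(BCDEF-aryloxy)benzaldehyde, the aryloxy group being 20 less its hydroxyl hydrogen | O=Cc1cc(OCc9ccccc9)c(Oc2cc(OCc9ccccc9)c(Oc3cc(OCc9ccccc9)c(OCc9ccccc9)c(OCc9ccccc9)c3Oc3cc(OCc9ccccc9)c(Oc4cc(OCc9ccccc9)c(OCc9ccccc9)c(OCc9ccccc9)c4Oc4cc(OCc9ccccc9)c(OCc9ccccc9)c(OCc9ccccc9)c4)c(OCc9ccccc9)c3)c(OCc9ccccc9)c2)c(OCc9ccccc9)c1
F2 | step 16 | hexamer formate: formate ester of F3 | O=COc1cc(OCc9ccccc9)c(Oc2cc(OCc9ccccc9)c(Oc3cc(OCc9ccccc9)c(OCc9ccccc9)c(OCc9ccccc9)c3Oc3cc(OCc9ccccc9)c(Oc4cc(OCc9ccccc9)c(OCc9ccccc9)c(OCc9ccccc9)c4Oc4cc(OCc9ccccc9)c(OCc9ccccc9)c(OCc9ccccc9)c4)c(OCc9ccccc9)c3)c(OCc9ccccc9)c2)c(OCc9ccccc9)c1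
F3 | step 16 | hexamer phenol: 3,5-bis(benzyloxy)-4-(BCDEF-aryloxy)phenol (fifteen benzyl ethers, one free hydroxyl on ring A) | Oc1cc(OCc9ccccc9)c(Oc2cc(OCc9ccccc9)c(Oc3cc(OCc9ccccc9)c(OCc9ccccc9)c(OCc9ccccc9)c3Oc3cc(OCc9ccccc9)c(Oc4cc(OCc9ccccc9)c(OCc9ccccc9)c(OCc9ccccc9)c4Oc4cc(OCc9ccccc9)c(OCc9ccccc9)c(OCc9ccccc9)c4)c(OCc9ccccc9)c3)c(OCc9ccccc9)c2)c(OCc9ccccc9)c1
F4 | step 12 | 4-fluoro-3,5-dimethoxybenzaldehyde | COc1cc(C=O)cc(OC)c1F
F5 | step 12 | 4-fluoro-3,5-dihydroxybenzaldehyde | O=Cc1cc(O)c(F)c(O)c1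
F6 | step 12 | 3,5-bis(benzyloxy)-4-fluorobenzaldehyde | O=Cc1cc(OCc9ccccc9)c(F)c(OCc9ccccc9)c1
F7 | step 15 | dibenzyl 2-diazomalonate | [N-]=[N+]=C(C(=O)OCc1ccccc1)C(=O)OCc1ccccc1
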